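The reagent is charged one to one on the left-handed substrate, L, so one concentration sets the order of the rate. Reagent and L fall together, and a rate proportional to both goes as L squared.

| flask | left-handed substrate | right-handed substrate | reagent | catalyst | temperature | remark | time |
|---|---|---|---|---|---|---|---|
| south-east | 0.50 M | 0.50 M | 1 equiv | 1 mol% | 15 °C | run made earlier |  |
| north | 0.25 M | 0.25 M | 1 equiv | 1 mol% | 26 °C | run made earlier |  |
| west | 0.38 M | 0.38 M | 1 equiv | 1 mol% | 15 °C | run made earlier |  |
| south | 0.50 M | 0.50 M | 1 equiv | 2 mol% | 26 °C | run made earlier |  |
| amber | 0.50 M | 0.50 M | 1.00 equiv (fed, over 12 min) | 1 mol% | 20 °C | all else is in the flask from the start; the feed brings no volume worth counting | 15 min |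
| grey | 0.50 M | 0.50 M | 1.00 equiv | 1 mol% |  | everything together at the start at −20 °C, warmed to 20 °C at 12 min | 15 min |
| green | 0.50 M | 0.50 M | 1.00 equiv | 1 mol% | 20 °C | everything together at the start | 15 min |
| ochre | 0.50 M | 0.50 M | 1.00 equiv (in portions, 3, over 12 min) | 1 mol% | 20 °C | first portion at the start, last at 12 min | 15 min |
| blue | 0.50 M | 0.50 M | 1.00 equiv (fed, over 12 min) | 1 mol% |  | the addition at −20 °C, then warmed to 20 °C; the feed brings no volume worth counting | 15 min |

| run | time / min | left-handed product / % | left-handed substrate / % |
|---|---|---|---|
| south-east | 1.33 | 30.7 | 21.0 |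
| south-east | 2.50 | 35.7 | 13.2 |
| south-east | 4.00 | 40.2 | 10.0 |
| south-east | 8.00 | 43.5 | 7.4 |
| south-east | 15.0 | 46.5 | 5.4 |
| north | 0.667 | 14.8 | 37.7 |
| north | 1.33 | 19.2 | 29.0 |
| north | 2.50 | 23.7 | 25.7 |
| north | 5.00 | 31.5 | 18.9 |
| north | 10.0 | 34.6 | 13.7 |
| west | 0.833 | 16.6 | 33.0 |
| west | 2.50 | 30.6 | 19.0 |
| west | 4.00 | 34.8 | 14.1 |
| west | 6.00 | 36.6 | 11.7 |
| west | 10.0 | 40.8 | 9.5 |
| south | 0.667 | 37.9 | 14.1 |
| south | 1.33 | 39.3 | 8.9 |
| south | 2.50 | 43.6 | 7.0 |
| south | 5.00 | 45.7 | 3.7 |
| south | 10.0 | 46.7 | 3.2 |

(scatter of a reading: 1 percentage point)

- catalyst is single-handed; left-handed substrate and right-handed substrate are mirror images of each other, charged as a racemate, each of them at the stated concentration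
- what was read earlier has a scatter of 1 percentage point, one standard deviation

- the best flask by amount of left-handed product, in percent of the left-handed substrate and right-handed substrate together charged; "all alike" if 1.5 percentage points covers them all (amber / grey / green / ochre / blue / all alike)
- amount of left-handed product at the end, in percent of the left-handed substrate and right-handed substrate together charged, amber
- amount of left-handed product at the end, in percent of the left-handed substrate and right-handed substrate together charged, grey
- amount of left-handed product at the end, in percent of the left-handed substrate and right-handed substrate together charged, green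
- amount of left-handed product at the end, in percent of the left-handed substrate and right-handed substrate together charged, ochre
- amount of left-handed product at the end, in percent of the left-handed substrate and right-handed substrate together charged, blue

In the south-east run, product and L add to 51.9 % at its last reading, about what the charge of L allows, so I count reacted L as product. So I plot the reciprocal of L, as a fraction of the racemate charged, against time. The mean slope from the start, κ, is my second-order clock, and the halving time of whatever L stands is the reciprocal of κL.

The south-east run reads 1.10 min⁻¹. The south run, per 1 mol% of catalyst, reads 1.46 min⁻¹. 20 °C lies near the middle of 15 °C and 26 °C, so I take the geometric mean, κ = 1.27 min⁻¹, for 1 mol% at 20 °C.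

The ladder starts fast. In the south-east run the first reading gives a slope of 2.08 min⁻¹, and at that slope the charge of L in that run halves in about 0.962 min. Next the clock slows: from 4.00 min on, that run's slope is 0.774 min⁻¹, less than the early one, and my mean carries this in.

With κ, green ends at L = 4.75 %, which gives 45.2 % product. There the halving time is 16.6 min, longer than the whole 15 min, so the tail creeps. A flask with its reaction put off entirely to the last 3.00 min comes by κ to an estimated 32.8 %, so I expect the delayed flasks between these figures, and green first.

The forecast names green, with 45.6 % there, 42.5 % in amber, 41.7 % in grey, 41.7 % in ochre and 40.5 % in blue: “Feeding or cold delays reaction, leaving 3 minutes to finish.” Its green stands above my figure.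

The flasks give green as best at 45.7 %, then grey 41.4 %, amber 40.9 %, blue 40.3 % and ochre 39.0 %.

    reagent + catalyst + left-handed substrate → catalyst + left-handed product (k = 11.6 M⁻² s⁻¹, Ea = 44.0 kJ mol⁻¹)
    reagent + catalyst + right-handed substrate → catalyst + right-handed product (k = 0.149 M⁻² s⁻¹, Ea = 57.0 kJ mol⁻¹)
    catalyst ⇌ dormant form (K = 1.50, k = 0.00440 s⁻¹, Ea = 95.0 kJ mol⁻¹, ΔH = 20.0 kJ mol⁻¹)
    (constants at 20 °C)

Green holds L at 4.31 % against my 4.75 %. The neighbour of green with 0.25 mol% of catalyst tests the clock further. Scaled by loading, κ becomes 0.317 min⁻¹, which gives L = 14.8 % and 35.2 % product. That neighbour holds 12.2 % of L, so my reckoned L stands 2.6 percentage points above it, and its left-handed product stands at 37.8 %.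

All runs come from a simulation for substances that don't exist; scatter was added.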